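Take a closed, stirred vessel at constant temperature, holding a racemate, a single-handed free catalyst, reagent and a trace of impurity.

- beta: left-handed substrate 0.050 M; right-handed substrate 0.050 M; reagent 3 equiv; free catalyst 0.1 mol%; impurity 19 µM; run made earlier
- flask: left-handed substrate 0.050 M; reagent 1.50 equiv; free catalyst 0.1 mol%; impurity 19 µM; right-handed substrate 0.050 M; time 1.5 h

beta run (percent of the left-handed substrate and right-handed substrate together charged)

| time / min | right-handed substrate / % | left-handed substrate / % |
|---|---|---|
| 1.33 | 41 | 28 |
| 2.50 | 34 | 21 |
| 4.00 | 30 | 16 |
| 6.00 | 28 | 7 |
| 10.0 | 22 | 8 |
| 20.0 | 15 | 2 |

(each reading ± 2 percentage points)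

- whether the excess of right-handed substrate over left-handed substrate among what is left of the two reaches 99% by 1.5 h (no / yes)
- the highest excess of right-handed substrate over left-handed substrate among what is left of the two up to 1.5 h

- free catalyst is single-handed; left-handed substrate and right-handed substrate are mirror images of each other, charged as a racemate, each of them at the stated concentration

Begin with the beta run. Turn each reading into the fraction of its own charge left, take logarithms, and divide the left-handed sum by the right-handed sum. This gives a selectivity factor, s, of 2.60, as a reading. Use it as a rule, for this racemate with this free catalyst: the left-handed fraction left equals the right-handed fraction left raised to the power s.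

Turn the time first. The beta run reads an excess of 76.5% at 20.0 min. Assuming one reagent per substrate, its charge covers 150% of the pair, more than the pair needs, so by the rule a longer time raises the excess.

Now turn the reagent. In the asked flask, 1.50 equiv covers 75.0% of the pair, less than the pair needs, which makes reagent the limiting reagent, so, still assuming one reagent per substrate, the two fractions left must add up to at least 50.0%. Solve this with the rule: right-handed substrate keeps 40.5% of its own charge and left-handed substrate 9.55% of its own. The excess there is 61.8%. Call it the reagent ceiling, the excess reckoned for the point where the substrate reacted equals the reagent charged. Commit to a top at or below it, and to "no", since the ceiling is lower than 99%.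

The forecast also says no, but it puts the top at 90%, higher than this ceiling, holding that “Excess rises monotonically, so the top value is the 1.5 h value”.

The simulated flask gives no and a top of 56.7%, lower than the ceiling.

    reagent + free catalyst + left-handed substrate → free catalyst + left-handed product (k = 93100 M⁻² min⁻¹)
    reagent + free catalyst + right-handed substrate → free catalyst + right-handed product (k = 35400 M⁻² min⁻¹)
    free catalyst + impurity → spent catalyst (k = 3.65 × 10⁵ M⁻¹ min⁻¹)
    reagent ⇌ dormant form (K = 0.869, k = 0.0584 min⁻¹)

Now take a neighbouring flask with the reagent cut to 0.380 equiv, its other charges and its time as in the asked flask. That charge covers 19.0% of the pair, so the fractions left add up to at least 162%. The rule then gives right-handed 88.7% and left-handed 73.3% of their own charges, and a ceiling of 9.52%. That neighbouring flask ends with 0.19% of its reagent, 73% of its left-handed charge and 89% of its right-handed charge, and its top is 9.57%.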